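Assumption: telescoped one-pot operations (steps 2, 8, 13, 16) are each counted as one step; resorcinol and (R)-glycidol are purchased.

## Retrosynthetic overview

1. Palstatin ⇒ acid deprotection of 20 ⇒ Suzuki–Miyaura disconnection of the flavone C2–aryl bond into benzodioxanyl boronate 13 and 2-iodochromone 19.
2. 13 ⇒ Ir-catalysed arene C–H borylation of 12 ⇒ Ni/photoredox C(sp3)–H arylation (new) of benzodioxane 11 at C3 with aryl bromide 5, trans to the C2 substituent.
3. 11 ⇒ dioxane ring made first: Mitsunobu of (R)-glycidol onto 2-hydroxy-6-methoxybenzaldehyde, Baeyer–Villiger, 6-exo epoxide opening (sets C2).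
4. 19 ⇒ pyranone ring made separately: Ir C–H borylation/oxidation of resorcinol bis-MOM ether, ortho-formylation, ethynyl addition, oxidation/cyclisation, C2 zincation/iodination.
5. All three arenes come from resorcinol; ring order is dioxane ring, pyranone ring (in parallel), union, deprotection.

## Route

**Step 1**
Reactants: 1 resorcinol
Product: 2 1,3-dimethoxybenzene
Conditions: MeI (2.5 equiv), K2CO3, acetone, reflux
Reagents that add atoms: iodomethane, CI
Why: Double Williamson O-methylation (SN2) of the phenoxides.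

**Step 2**
Reactants: 2 1,3-dimethoxybenzene
Product: 3 2,6-dimethoxyphenol
Conditions: n-BuLi, THF, 0 °C → rt; B(OMe)3, −78 °C → rt; then H2O2, AcOH, 0 °C → rt
Reagents that add atoms: hydrogen peroxide, OO (supplies the phenolic O)
Why: Directed ortho-metalation at C2 between the two methoxy groups, then borylation and oxidative C–B to C–O conversion.

**Step 3**
Reactants: 3 2,6-dimethoxyphenol
Product: 4 4-bromo-2,6-dimethoxyphenol
Conditions: NBS, NaH (cat.), CHCl3, −45 °C → rt
Reagents that add atoms: N-bromosuccinimide, O=C1CCC(=O)N1Br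
Why: Electrophilic aromatic bromination directed para to the phenol(ate).

**Step 4**
Reactants: 4 4-bromo-2,6-dimethoxyphenol
Product: 5 tert-butyl (4-bromo-2,6-dimethoxyphenyl) carbonate
Conditions: Boc2O, DMAP (10 mol %), Et3N, CH2Cl2, rt
Reagents that add atoms: di-tert-butyl dicarbonate, CC(C)(C)OC(=O)OC(=O)OC(C)(C)C
Why: DMAP-catalysed O-acylation; the carbonate has no abstractable α-oxy C–H, makes the bromide less electron-rich for Ni oxidative addition, and is acid-labile.

**Step 5**
Reactants: 2 1,3-dimethoxybenzene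
Product: 6 2,6-dimethoxybenzaldehyde
Conditions: n-BuLi, THF, 0 °C → rt; DMF, 0 °C; aq. HCl
Reagents that add atoms: N,N-dimethylformamide, CN(C)C=O
Why: Directed ortho-metalation at C2 followed by formylation.

**Step 6**
Reactants: 6 2,6-dimethoxybenzaldehyde
Product: 7 2-hydroxy-6-methoxybenzaldehyde
Conditions: BCl3 (1.1 equiv), CH2Cl2, −78 → 0 °C
Reagents that add atoms: none
Why: Chelation-controlled Lewis-acid demethylation ortho to the carbonyl; the boron chelate stops the reaction after one ether is cleaved.

**Step 7**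
Reactants: 7 2-hydroxy-6-methoxybenzaldehyde; 8 (R)-glycidol
Product: 9 (S)-2-methoxy-6-(oxiran-2-ylmethoxy)benzaldehyde
Conditions: PPh3, DIAD, THF, 0 °C → rt
Reagents that add atoms: none
Why: Mitsunobu etherification at the primary carbinol carbon; the epoxide stereocentre is untouched (R to S is only a CIP priority change).

**Step 8**
Reactants: 9 (S)-2-methoxy-6-(oxiran-2-ylmethoxy)benzaldehyde
Product: 10 (R)-(8-methoxy-2,3-dihydro-1,4-benzodioxin-2-yl)methanol
Conditions: mCPBA, NaHCO3, CH2Cl2, rt; then K2CO3, MeOH, rt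
Reagents that add atoms: m-chloroperoxybenzoic acid, OOC(=O)c1cccc(Cl)c1 (one O, becomes ring O1)
Why: Baeyer–Villiger (Dakin-type) aryl migration gives the aryl formate; methanolysis frees the phenoxide, which opens the epoxide 6-exo-tet at the internal carbon with inversion and so sets C2.

**Step 9**
Reactants: 10 (R)-(8-methoxy-2,3-dihydro-1,4-benzodioxin-2-yl)methanol
Product: 11 (S)-(8-methoxy-2,3-dihydro-1,4-benzodioxin-2-yl)methyl acetate
Conditions: Ac2O, pyridine, DMAP (cat.), CH2Cl2, rt
Reagents that add atoms: acetic anhydride, CC(=O)OC(C)=O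
Why: O-acetylation (same geometry, descriptor changes by CIP priority); the acetate deactivates the exocyclic OCH2 and C2–H toward electrophilic hydrogen-atom abstraction in step 10.

**Step 10**
Reactants: 11 (S)-(8-methoxy-2,3-dihydro-1,4-benzodioxin-2-yl)methyl acetate (2.5 equiv, excess recovered); 5 tert-butyl (4-bromo-2,6-dimethoxyphenyl) carbonate (1.0 equiv)
Product: 12 [(2R,3R)-3-{4-[(tert-butoxycarbonyl)oxy]-3,5-dimethoxyphenyl}-8-methoxy-2,3-dihydro-1,4-benzodioxin-2-yl]methyl acetate
Conditions: Ir[dF(CF3)ppy]2(dtbbpy)PF6 (2 mol %), NiBr2·glyme (10 mol %), dtbbpy (12 mol %), 3-acetoxyquinuclidine (1.1 equiv), DMSO, 450 nm LEDs, 25 °C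
Reagents that add atoms: none
Why: Proposed new method: the photo-oxidised quinuclidine (aminium radical cation) abstracts the most hydridic, least hindered C–H of 11, the ring OCH2 at C3 (exocyclic OCH2 is acetate-deactivated, C2–H is tertiary and β-acyloxy, ArOCH3 is primary); the α-aryloxy radical is captured by the ArNi(II)Br from 5, and Ni(III) reductive elimination on the face anti to CH2OAc gives the trans (3R) product with C2 untouched (its descriptor becomes R by priority change). The closest known reaction is Ni/photoredox HAT α-oxy C(sp3)–H arylation of simple cyclic dialkyl ethers with aryl bromides, not shown for the α-aryloxy C–H of a substituted 1,4-benzodioxane or with substrate-controlled diastereoselectivity.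

**Step 11**
Reactants: 12 (the 2R,3R diester above)
Product: 13 [(2R,3R)-3-{4-[(tert-butoxycarbonyl)oxy]-3,5-dimethoxyphenyl}-8-methoxy-6-(4,4,5,5-tetramethyl-1,3,2-dioxaborolan-2-yl)-2,3-dihydro-1,4-benzodioxin-2-yl]methyl acetate
Conditions: [Ir(OMe)(cod)]2 (2.5 mol %), dtbpy (5 mol %), B2pin2 (1.2 equiv), THF, 80 °C
Reagents that add atoms: bis(pinacolato)diboron, CC1(C)OB(OC1(C)C)B1OC(C)(C)C(C)(C)O1
Why: Sterically governed Ir-catalysed arene C–H borylation; C6–H is the only aryl C–H with no ortho substituent (C5 and C7 are ortho to oxygen, both C–H of the other ring are flanked on both sides).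

**Step 12**
Reactants: 1 resorcinol
Product: 14 1,3-bis(methoxymethoxy)benzene
Conditions: MOMCl (2.5 equiv), i-Pr2NEt, CH2Cl2, 0 °C → rt
Reagents that add atoms: chloromethyl methyl ether, COCCl
Why: O-alkylation of both phenols to MOM acetals, which carry no aryl C–H and survive base, Grignard and zinc amide.

**Step 13**
Reactants: 14 1,3-bis(methoxymethoxy)benzene
Product: 15 3,5-bis(methoxymethoxy)phenol
Conditions: [Ir(OMe)(cod)]2 (1 mol %), dtbpy (2 mol %), B2pin2 (0.7 equiv), THF, 80 °C; then aq. NaOH, H2O2, 0 °C → rt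
Reagents that add atoms: hydrogen peroxide, OO (phenolic O; boron is not retained)
Why: Ir-catalysed C–H borylation at C5, the only C–H meta to both substituents, then boronate oxidation in the same pot.

**Step 14**
Reactants: 15 3,5-bis(methoxymethoxy)phenol
Product: 16 2-hydroxy-4,6-bis(methoxymethoxy)benzaldehyde
Conditions: MgCl2, Et3N, (CH2O)n, MeCN, reflux
Reagents that add atoms: paraformaldehyde (formaldehyde), C=O
Why: Magnesium-phenoxide-mediated ortho-formylation (Casnati–Skattebøl), exclusively ortho to the free OH; the two ortho positions are equivalent.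

**Step 15**
Reactants: 16 2-hydroxy-4,6-bis(methoxymethoxy)benzaldehyde
Product: 17 1-[2-hydroxy-4,6-bis(methoxymethoxy)phenyl]prop-2-yn-1-ol (racemic, used crude)
Conditions: HC≡CMgBr (3 equiv), THF, 0 °C → rt
Reagents that add atoms: ethynylmagnesium bromide, C#C[Mg]Br
Why: Grignard 1,2-addition to the aldehyde after deprotonation of the phenol; the carbinol centre is destroyed in the next step.

**Step 16**
Reactants: 17 (the propargylic alcohol above)
Product: 18 5,7-bis(methoxymethoxy)-4H-chromen-4-one
Conditions: MnO2, CH2Cl2, rt; then Et2NH, EtOH, rt → 50 °C, AcOH (cat.)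
Reagents that add atoms: none
Why: Oxidation to the o-hydroxyaryl ynone, amine conjugate addition to the enaminone, then 6-endo oxa-Michael addition/elimination closes the pyranone ring.

**Step 17**
Reactants: 18 5,7-bis(methoxymethoxy)-4H-chromen-4-one
Product: 19 2-iodo-5,7-bis(methoxymethoxy)-4H-chromen-4-one
Conditions: TMPZnCl·LiCl (1.3 equiv), THF, 25 °C; then I2, 0 °C
Reagents that add atoms: iodine, II
Why: Deprotonative zincation at C2–H (most acidic site, α to the ring oxygen and β to the carbonyl) followed by iodinolysis.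

**Step 18**
Reactants: 13 (the aryl boronate); 19 2-iodo-5,7-bis(methoxymethoxy)-4H-chromen-4-one
Product: 20 [(2R,3R)-6-[5,7-bis(methoxymethoxy)-4-oxo-4H-chromen-2-yl]-3-{4-[(tert-butoxycarbonyl)oxy]-3,5-dimethoxyphenyl}-8-methoxy-2,3-dihydro-1,4-benzodioxin-2-yl]methyl acetate
Conditions: Pd(dppf)Cl2 (5 mol %), K3PO4, 1,4-dioxane/H2O (9:1), 50 °C
Reagents that add atoms: none
Why: Suzuki–Miyaura coupling of the vinylogous acyl iodide with the aryl boronate forms the flavone C2–C1′ bond; both stereocentres are remote and untouched, and any partial loss of acetate or Boc is harmless.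

**Step 19**
Reactants: 20 (the protected flavonolignan)
Product: 21 Palstatin
Conditions: 3 M HCl, MeOH/THF, 50 °C
Reagents that add atoms: none
Why: Acid hydrolysis of both MOM acetals, Boc cleavage and acid-catalysed methanolysis of the acetate; C2 cannot epimerise and the trans-benzodioxane is the thermodynamic isomer, so any reversible benzylic ionisation returns the same product.

## Compound list

1 | resorcinol | Oc1cccc(O)c1 | starting material
2 | 1,3-dimethoxybenzene | COc1cccc(OC)c1 | intermediate
3 | 2,6-dimethoxyphenol | COc1cccc(OC)c1O | intermediate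
4 | 4-bromo-2,6-dimethoxyphenol | COc1cc(Br)cc(OC)c1O | intermediate
5 | tert-butyl (4-bromo-2,6-dimethoxyphenyl) carbonate | COc1cc(Br)cc(OC)c1OC(=O)OC(C)(C)C | intermediate
6 | 2,6-dimethoxybenzaldehyde | COc1cccc(OC)c1C=O | intermediate
7 | 2-hydroxy-6-methoxybenzaldehyde | COc1cccc(O)c1C=O | intermediate
8 | (R)-glycidol | OC[C@@H]1CO1 | starting material
9 | (S)-2-methoxy-6-(oxiran-2-ylmethoxy)benzaldehyde | COc1cccc(OC[C@@H]2CO2)c1C=O | intermediate
10 | (R)-(8-methoxy-2,3-dihydro-1,4-benzodioxin-2-yl)methanol | C1Oc2cccc(OC)c2O[C@@H]1CO | intermediate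
11 | (S)-(8-methoxy-2,3-dihydro-1,4-benzodioxin-2-yl)methyl acetate | C1Oc2cccc(OC)c2O[C@@H]1COC(C)=O | intermediate
12 | [(2R,3R)-3-{4-[(tert-butoxycarbonyl)oxy]-3,5-dimethoxyphenyl}-8-methoxy-2,3-dihydro-1,4-benzodioxin-2-yl]methyl acetate | COc1cc([C@H]2Oc3cccc(OC)c3O[C@@H]2COC(C)=O)cc(OC)c1OC(=O)OC(C)(C)C | intermediate
13 | 6-(pinacolboryl) derivative of 12 (name in step 11) | COc1cc([C@H]2Oc3cc(B4OC(C)(C)C(C)(C)O4)cc(OC)c3O[C@@H]2COC(C)=O)cc(OC)c1OC(=O)OC(C)(C)C | intermediate
14 | 1,3-bis(methoxymethoxy)benzene | COCOc1cccc(OCOC)c1 | intermediate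
15 | 3,5-bis(methoxymethoxy)phenol | COCOc1cc(O)cc(OCOC)c1 | intermediate
16 | 2-hydroxy-4,6-bis(methoxymethoxy)benzaldehyde | COCOc1cc(O)c(C=O)c(OCOC)c1 | intermediate
17 | 1-[2-hydroxy-4,6-bis(methoxymethoxy)phenyl]prop-2-yn-1-ol (racemic) | COCOc1cc(O)c(C(O)C#C)c(OCOC)c1 | intermediate
18 | 5,7-bis(methoxymethoxy)-4H-chromen-4-one | O=c1ccoc2cc(OCOC)cc(OCOC)c12 | intermediate
19 | 2-iodo-5,7-bis(methoxymethoxy)-4H-chromen-4-one | O=c1cc(I)oc2cc(OCOC)cc(OCOC)c12 | intermediate
20 | [(2R,3R)-6-[5,7-bis(methoxymethoxy)-4-oxo-4H-chromen-2-yl]-3-{4-[(tert-butoxycarbonyl)oxy]-3,5-dimethoxyphenyl}-8-methoxy-2,3-dihydro-1,4-benzodioxin-2-yl]methyl acetate | COc1cc([C@H]2Oc3cc(-c4cc(=O)c5c(OCOC)cc(OCOC)cc5o4)cc(OC)c3O[C@@H]2COC(C)=O)cc(OC)c1OC(=O)OC(C)(C)C | intermediate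
21 | Palstatin, 5,7-dihydroxy-2-[(2R,3R)-3-(4-hydroxy-3,5-dimethoxyphenyl)-2-(hydroxymethyl)-8-methoxy-2,3-dihydro-1,4-benzodioxin-6-yl]-4H-chromen-4-one | COc1cc([C@H]2Oc3cc(-c4cc(=O)c5c(O)cc(O)cc5o4)cc(OC)c3O[C@@H]2CO)cc(OC)c1O | target

## Totals

Total step count: 19.
Longest linear sequence: 10 steps (1, 5, 6, 7, 8, 9, 10, 11, 18, 19).

## Steps most likely to fail

1. **Step 10 (proposed new C(sp3)–H arylation).** Risks are wrong-site abstraction, over-reaction at the new benzylic C3–H, erosion of C2 by reversible abstraction, and the need for excess 11.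
   Fallback (known chemistry): drop the C–H arylation and build the aryl-bearing carbon by the classical β-O-4/quinone-methide sequence.
   - Mitsunobu etherification (inversion) of 2-(benzyloxy)-6-methoxyphenol with methyl (S)-3-silyloxy-2-hydroxypropanoate.
   - Ester to aldehyde, then addition of the aryl Grignard from silyl-protected 4.
   - Hydrogenolysis of the benzyl ether, then acid-promoted ring closure through the p-quinone methide, which gives the trans (2R,3R) benzodioxane under thermodynamic control.
   - Continue with steps 11, 18 and 19.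

2. **Step 11 (late-stage Ir borylation).** Risk is incomplete C6 versus C5 selectivity on the benzodioxane arene.
   Fallback: install the handle before the ring is built. Convert 2 to 1-chloro-3,5-dimethoxybenzene (Ir borylation, then CuCl2), run the same sequence (the aryl chloride is not touched by the Ni/photoredox step), and turn C6–Cl into C6–Bpin by Pd-catalysed Miyaura borylation.

3. **Step 17 (C2 zincation/iodination of the chromone).** Risks are regiochemistry of metalation and stability of the 2-iodochromone.
   Fallback: skip the iodide. Join 13 and 18 by Pd(II)-catalysed conjugate addition of the aryl boronate to the chromone (giving the flavanone), then dehydrogenate to the flavone (I2/DMSO or Pd(TFA)2/O2) before step 19.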